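The substrate cannot simply have become target: in the north-west run at 10.0 min substrate reads 2.7% and target 2.1%, so 95.2% of the charge is in neither.

| flask | substrate | reagent | temperature | remark | time |
|---|---|---|---|---|---|
| north-west | 0.025 M | 0.090 M | 41 °C | run made earlier |  |
| south-east | 0.038 M | 0.090 M | 55 °C | run made earlier |  |
| red | 0.050 M | 0.0900 M | 60 °C |  | 1.0 h |
| teal | 0.050 M | 0.0900 M | 35 °C |  | 1.0 h |

| run | time / min | target / % | substrate / % |
|---|---|---|---|
| north-west | 10.0 | 2.1 | 2.7 |
| north-west | 15.0 | 2.5 | 3.7 |
| north-west | 20.0 | 4.6 | 2.2 |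
| north-west | 40.0 | 5.7 | 2.5 |
| north-west | 50.0 | 7.9 | 3.3 |
| north-west | 80.0 | 8.1 | 4.6 |
| north-west | 120 | 9.6 | 1.3 |
| south-east | 6.00 | 4.6 | 3.9 |
| south-east | 15.0 | 5.6 | 5.5 |
| south-east | 20.0 | 6.9 | 3.5 |
| south-east | 30.0 | 9.6 | 3.3 |
| south-east | 40.0 | 10.4 | 4.0 |
| south-east | 50.0 | 10.9 | 3.9 |

(each reading ± 1 percentage point)

* the flask with the highest amount of target, in percent of the substrate charged ("all alike" if they lie within 1.5 percentage points) (red / teal / all alike)
* final target, as a percentage of the substrate charged, in red
* final target, as a percentage of the substrate charged, in teal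



Build the flask one process at a time, and solve it at its two ends.

1. Take just the main step, substrate + reagent → target. Reagent at 0.0900 M exceeds substrate at 0.050 M, so in this picture substrate is the limiting reagent, and the ceiling for red and teal is the whole charge.

2. Add a fast, unseen store that holds the substrate. This is the early end: target now grows at a pace, and the north-west pace of 2.1% in 10.0 min would need 7.94 h for the whole charge.

3. Suppose that target levels off. This is the late end: the north-west run reaches 9.6% by 120 min, with 89.1% still unseen, and the south-east run reaches 10.9% by 50.0 min. Take these last readings as plateaus, and join the ends: the fill time τ is the plateau divided by the early pace, 45.7 min at 41 °C, with target = plateau × (1 − exp(−t/τ)). The south-east run gives 14.2 min at 55 °C. Both are readings with scatter, from different charges.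

4. Let τ change by a constant factor per degree. Red gets 9.37 min, so its time is 6.40 fill times: on this reckoning red is at the late end, and with the south-east plateau I reckon 10.9%. Teal gets 75.4 min, so 0.796 fill times, and with the north-west plateau I reckon 5.27%.

The forecast says red, with 12.5% (9.5% to 16%) in red and 5.5% (3.5% to 8%) in teal, on the view that an intermediate “feeds target slowly, and most of it leaks elsewhere”. Its numbers stand above mine.

    2 substrate ⇌ resting dimer, settled at all times (K = 6000 L mol⁻¹, ΔH = −68.0 kJ mol⁻¹)
    substrate + reagent → target (k = 3.20 L mol⁻¹ min⁻¹, Ea = 59.0 kJ mol⁻¹)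
    substrate ⇌ dormant form (K = 2.50, k = 0.0800 min⁻¹, Ea = 106 kJ mol⁻¹, ΔH = −10.0 kJ mol⁻¹)
    2 reagent → self-condensation product (k = 0.990 L mol⁻¹ min⁻¹, Ea = 77.0 kJ mol⁻¹)
    (constants at 60 °C)

Red holds the most target, 14.0% against 3.03% in teal. At 1.00 h red has 74.7% of its substrate in resting dimer, the resting state, and 7.0% of its reagent left. From 45.7 min came red's 9.37 min, so at 10.0 h red has had 64.0 fill times, and it stands at 20.4%, above the plateau I used. Teal, left for 10.0 h, has 7.96 fill times, my plateau for it is 9.6%, and that flask holds 9.52%.

The earlier runs and the new flask stem from a simulated flask from invented constants; scatter was added.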